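Numbering (azulene): C1/C2 ring CH2, C3 carbinol (OH, isopropyl), C3a fusion CH, C4 ester carbon, C5 CH2, C6 methyl-bearing alkene carbon, C7 alkene CH, C8 ketone, C8a angular C-methyl.
Retrosynthesis: the vanillate C4–O bond is cut first; with C8 taken back to a silyl-protected carbinol and C4 to a methyl enol ether, the seven-membered ring is cut at C4–C5 and C8–C8a.
Enabling feature: the seven ring atoms divide into an oxygen-bearing carbon C4 on the C3a–C8a edge of the five-membered ring (a methoxy(cyclopentenyl)carbene) and the chain C5–C6(CH3)–C7–C8(O) (a 1-siloxy-3-methylbuta-1,3-diene).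
Forward: the five-membered ring is made first by ozonolysis/aldol ring contraction of (S)-terpinen-4-ol; the seven-membered ring is closed onto it by carbene transfer and Cope rearrangement; the aryl ester is joined last.
Stereochemistry: C3 comes from terpinen-4-ol; C8a is set in the Cope boat, steered by a hydrogen bond from the free C3 hydroxyl to the carbene-derived methoxy oxygen; C3a (protonation) and C4 (hydride) are set anti to the angular methyl.

Key step: step 9

Assumption: (S)-(+)-terpinen-4-ol is used enantiopure (commercial material of lower enantiomeric purity would be upgraded first); its carbinol carbon is the only source of absolute configuration.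

Step 1
Reactants: 1 (S)-terpinen-4-ol
Product: 2 triethyl{[(1S)-4-methyl-1-(propan-2-yl)cyclohex-3-en-1-yl]oxy}silane
Conditions: TESOTf, 2,6-lutidine, CH2Cl2, 0 °C to rt
Reagents that add atoms: triethylsilyl trifluoromethanesulfonate, CC[Si](CC)(CC)OS(=O)(=O)C(F)(F)F
Why: Silyl triflate/hindered base silylation of a tertiary alcohol; the ether carries the carbinol through the aldol, oxidation and acyl chloride steps.

Step 2
Reactants: 2 triethylsilyl ether of terpinen-4-ol
Product: 4 (3S)-6-oxo-3-(propan-2-yl)-3-[(triethylsilyl)oxy]heptanal, via ozonide 3 (not isolated)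
Conditions: O3, CH2Cl2, −78 °C; then PPh3, −78 °C to rt
Reagents that add atoms: ozone, [O-][O+]=O
Why: Ozonolysis with reductive work-up cleaves the only C=C bond to the 1,6-keto aldehyde and leaves the stereocentre untouched.

Step 3
Reactants: 4 keto aldehyde
Product: 5 (5R)-2-methyl-5-(propan-2-yl)-5-[(triethylsilyl)oxy]cyclopent-1-ene-1-carbaldehyde
Conditions: Bn2NH·CF3CO2H (0.3 equiv), toluene, 50 °C
Reagents that add atoms: none
Why: Amine-catalysed intramolecular aldol condensation (the enamine of the aldehyde adds to the methyl ketone, 5-enolexo), which gives the cyclopentenecarbaldehyde and not the acetylcyclopentene; water is lost from the new aldol hydroxyl under general-acid assistance in preference to the less basic silyl ether.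

Step 4
Reactants: 5 enal
Product: 6 (5R)-2-methyl-5-(propan-2-yl)-5-[(triethylsilyl)oxy]cyclopent-1-ene-1-carboxylic acid
Conditions: NaClO2, NaH2PO4, 2-methylbut-2-ene, t-BuOH–H2O, 0 °C to rt
Reagents that add atoms: sodium chlorite, [Na+].[O-]Cl=O
Why: Pinnick oxidation of a hindered enal; the buffered medium spares the tertiary silyl ether and the scavenger removes hypochlorous acid.

Step 5
Reactants: 6 carboxylic acid
Product: 7 (5R)-2-methyl-5-(propan-2-yl)-5-[(triethylsilyl)oxy]cyclopent-1-ene-1-carbonyl chloride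
Conditions: 1-chloro-N,N,2-trimethylprop-1-en-1-amine, CH2Cl2, 0 °C to rt; used crude
Reagents that add atoms: 1-chloro-N,N,2-trimethylprop-1-en-1-amine, CC(C)=C(Cl)N(C)C
Why: Acid chloride formation with an α-chloroenamine under neutral conditions, so no HCl is formed that could cleave the silyl ether.

Step 6
Reactants: 7 acid chloride; 8 chromium hexacarbonyl, Cr(CO)6
Product: 11 pentacarbonyl{methoxy[(5R)-2-methyl-5-(propan-2-yl)-5-(triethylsilyloxy)cyclopent-1-en-1-yl]methylidene}chromium, via disodium pentacarbonylchromate 9 (not isolated), via sodium acylchromate 10 (not isolated)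
Conditions: Cr(CO)6, NaC10H8 (2 equiv), THF, −78 °C; 7, −78 to 0 °C; evaporate; MeOTf, CH2Cl2, 0 °C
Reagents that add atoms: methyl trifluoromethanesulfonate, COS(=O)(=O)C(F)(F)F
Why: Acid chloride route to alkoxycarbene complexes: the pentacarbonylchromate dianion is acylated and the acylchromate is O-methylated by a hard alkylating agent; this suits an alkenyl group that is not available as an organolithium.

Step 7
Reactants: 11 silyl-protected carbene complex
Product: 12 pentacarbonyl{[(5R)-5-hydroxy-2-methyl-5-(propan-2-yl)cyclopent-1-en-1-yl](methoxy)methylidene}chromium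
Conditions: HF·pyridine, THF, 0 °C
Reagents that add atoms: none
Why: Acidic fluoride cleaves the tertiary triethylsilyl ether without base (no deprotonation of the vinylogous positions) and without an N–H or O–H nucleophile that could exchange at the carbene carbon; the hydroxyl is freed because it directs step 9.

Step 8
Reactants: 13 3-methylbut-2-enal
Product: 14 (E)-tert-butyl(dimethyl)[(3-methylbuta-1,3-dien-1-yl)oxy]silane
Conditions: TBSOTf, Et3N, Et2O, 0 °C to rt
Reagents that add atoms: tert-butyldimethylsilyl trifluoromethanesulfonate, CC(C)(C)[Si](C)(C)OS(=O)(=O)C(F)(F)F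
Why: O-Silylation of the enal and γ-deprotonation (silyl dienol ether formation) give the 1-siloxy-1,3-diene, E at the enol ether bond.

Step 9
Reactants: 12 hydroxy carbene complex; 14 siloxydiene (4 equiv)
Product: 16 (3R,8R,8aS)-8-{[tert-butyl(dimethyl)silyl]oxy}-4-methoxy-6,8a-dimethyl-3-(propan-2-yl)-1,2,3,5,8,8a-hexahydroazulen-3-ol, via cis-divinylcyclopropane 15 (not isolated)
Conditions: toluene, CO (1 atm), base-washed sealed tube, 70 °C, then 115 °C
Reagents that add atoms: none
Why: The unsubstituted terminus C5 of the dienol ether, its most nucleophilic and least hindered carbon, adds to the electrophilic carbene carbon C4 and the chromate closes on C6 of the oxygen-stabilised allyl cation, so the distal double bond is cyclopropanated and Cr(CO)5 is taken up by CO as Cr(CO)6, while the tetrasubstituted alkenyl group shuts off the competing (4+2) mode. The closest known reaction type is the cyclopropanation of electron-rich 1,3-dienes by alkenyl(alkoxy) Fischer carbene complexes with in situ divinylcyclopropane Cope rearrangement (formal 4+3). The seven-membered ring closes by the [3,3] shift of 15 through the endo boat, C8–C8a forming as the cyclopropane bond C4–C6 breaks (the cyclopropane itself closes 3-exo). C8a: in that boat the methoxy oxygen on C4 lies on the cyclopentene face opposite to the breaking C4–C6 bond and next to C3, where the free hydroxyl hydrogen-bonds to it in a six-membered ring, so C6–C7=C8 is held on the isopropyl face and C8 bonds to C8a anti to the hydroxyl (methyl cis to OH); a silyl ether at C3 offers no such bias, which is why it was removed in step 7. C8: the boat places the E-siloxy group outside, trans to the C8a methyl (8R), a centre that is erased later. The step needs distal-bond attack, secured by the polarisation of the 1-oxydiene and the hindrance at the carbene carbon, and convergence of all cyclopropane isomers on the hydrogen-bonded boat, expected because the donor-substituted, doubly allylic C4–C6 bond should open reversibly at the 115 °C that the hindered Cope requires.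

Step 10
Reactants: 16 hydroxy enol ether (crude, kept free of acid)
Product: 17 (3R,8R,8aS)-8-{[tert-butyl(dimethyl)silyl]oxy}-4-methoxy-6,8a-dimethyl-3-(propan-2-yl)-3-[(triethylsilyl)oxy]-1,2,3,5,8,8a-hexahydroazulene
Conditions: TESOTf, 2,6-lutidine, CH2Cl2, −78 to 0 °C
Reagents that add atoms: triethylsilyl trifluoromethanesulfonate, CC[Si](CC)(CC)OS(=O)(=O)C(F)(F)F
Why: Silyl triflate silylation of the tertiary alcohol before any contact with acid; as a free γ-hydroxy enol ether the C3 oxygen would ionise and be lost (vinylogous), the silyl ether is a far poorer leaving group, and its bulk adds to the shielding of the lower face in steps 11 and 12.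

Step 11
Reactants: 17 bis-silyl enol ether
Product: 18 (3R,3aR,8R,8aS)-8-{[tert-butyl(dimethyl)silyl]oxy}-6,8a-dimethyl-3-(propan-2-yl)-3-[(triethylsilyl)oxy]-2,3,3a,5,8,8a-hexahydroazulen-4(1H)-one
Conditions: AcOH–NaOAc buffer (1 M, pH about 4.7), THF–H2O, 40 °C
Reagents that add atoms: water, O
Why: Enol ether hydrolysis in a concentrated weak-acid buffer, where rate-limiting C-protonation (general-acid catalysed) is favoured over ionisation of the C3 siloxy group (specific-acid catalysed); the proton is expected to reach C3a anti to the angular methyl and the siloxy group, giving the trans ring fusion, and the β,γ-alkene is not moved into conjugation under these conditions.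

Step 12
Reactants: 18 ketone
Product: 19 (3R,3aS,4R,8R,8aS)-8-{[tert-butyl(dimethyl)silyl]oxy}-6,8a-dimethyl-3-(propan-2-yl)-3-[(triethylsilyl)oxy]-1,2,3,3a,4,5,8,8a-octahydroazulen-4-ol
Conditions: LiBH(s-Bu)3 (L-Selectride), THF, −78 °C; then NaOH, H2O2
Reagents that add atoms: none
Why: Bulky hydride reduction at low temperature, without enolisation; hydride should reach C4 from the face of H-3a, away from the angular methyl on C8a (1,3 to the carbonyl) and the C3 siloxy group, so the new hydroxyl is cis to both (4R).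

Step 13
Reactants: 19 bis-silyl alcohol
Product: 20 (3R,3aS,4R,8R,8aS)-6,8a-dimethyl-3-(propan-2-yl)-1,2,3,3a,4,5,8,8a-octahydroazulene-3,4,8-triol
Conditions: TBAF, THF, rt to 45 °C
Reagents that add atoms: none
Why: Fluoride cleaves both alkyl silyl ethers; at this stage the molecule has no carbonyl group that the basic reagent could harm.

Step 14
Reactants: 20 triol
Product: 21 (3R,3aS,4R,8aS)-3,4-dihydroxy-6,8a-dimethyl-3-(propan-2-yl)-2,3,3a,4,5,8a-hexahydroazulen-8(1H)-one
Conditions: MnO2, CH2Cl2, rt
Reagents that add atoms: none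
Why: MnO2 oxidises only the allylic C8 alcohol to the β-methyl enone; the homoallylic secondary C4 alcohol and the tertiary alcohol are inert.

Step 15
Reactants: 22 vanillic acid
Product: 24 4-{[tert-butyl(dimethyl)silyl]oxy}-3-methoxybenzoic acid, via bis-silyl derivative 23 (not isolated)
Conditions: TBSCl (2.5 equiv), imidazole, DMF, rt; then AcOH–THF–H2O, rt
Reagents that add atoms: tert-butyldimethylsilyl chloride, CC(C)(C)[Si](C)(C)Cl
Why: Bis-silylation followed by selective hydrolysis of the labile silyl ester leaves the aryl silyl ether, which blocks the phenol during esterification.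

Step 16
Reactants: 21 enone diol; 24 protected vanillic acid
Product: 26 (3R,3aS,4R,8aS)-3-hydroxy-6,8a-dimethyl-8-oxo-3-(propan-2-yl)-1,2,3,3a,4,5,8,8a-octahydroazulen-4-yl 4-{[tert-butyl(dimethyl)silyl]oxy}-3-methoxybenzoate, via mixed anhydride 25 (not isolated)
Conditions: 24, 2,4,6-trichlorobenzoyl chloride, Et3N, THF, rt; then 21, DMAP, toluene, rt
Reagents that add atoms: none
Why: Yamaguchi esterification: DMAP transfers the less hindered aroyl group of the mixed anhydride to the secondary C4 hydroxyl with retention, and the tertiary C3 hydroxyl does not acylate.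

Step 17
Reactants: 26 silyl-protected ester
Product: 27 (3R,3aS,4R,8aS)-3-hydroxy-6,8a-dimethyl-8-oxo-3-(propan-2-yl)-1,2,3,3a,4,5,8,8a-octahydroazulen-4-yl 4-hydroxy-3-methoxybenzoate
Conditions: TBAF, AcOH (1:1), THF, 0 °C
Reagents that add atoms: none
Why: Buffered fluoride cleaves the aryl silyl ether without exposing the δ-acyloxy enone to base, which could cause vinylogous elimination of the benzoate.

Compound list
1 | (S)-terpinen-4-ol, (1S)-4-methyl-1-(propan-2-yl)cyclohex-3-en-1-ol | CC1=CC[C@](O)(C(C)C)CC1 | starting material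
2 | triethyl{[(1S)-4-methyl-1-(propan-2-yl)cyclohex-3-en-1-yl]oxy}silane | CC1=CC[C@](O[Si](CC)(CC)CC)(C(C)C)CC1 | intermediate
3 | ozonide of 2 (1,2,4-trioxolane across the former ring alkene, both new centres unassigned) | CC12CC[C@@](O[Si](CC)(CC)CC)(C(C)C)CC(OO1)O2 | intermediate (not isolated)
4 | (3S)-6-oxo-3-(propan-2-yl)-3-[(triethylsilyl)oxy]heptanal | O=CC[C@](O[Si](CC)(CC)CC)(C(C)C)CCC(C)=O | intermediate
5 | (5R)-2-methyl-5-(propan-2-yl)-5-[(triethylsilyl)oxy]cyclopent-1-ene-1-carbaldehyde | O=CC1=C(C)CC[C@@]1(O[Si](CC)(CC)CC)C(C)C | intermediate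
6 | (5R)-2-methyl-5-(propan-2-yl)-5-[(triethylsilyl)oxy]cyclopent-1-ene-1-carboxylic acid | OC(=O)C1=C(C)CC[C@@]1(O[Si](CC)(CC)CC)C(C)C | intermediate
7 | (5R)-2-methyl-5-(propan-2-yl)-5-[(triethylsilyl)oxy]cyclopent-1-ene-1-carbonyl chloride | ClC(=O)C1=C(C)CC[C@@]1(O[Si](CC)(CC)CC)C(C)C | intermediate
8 | chromium hexacarbonyl, Cr(CO)6 | O=C=[Cr](=C=O)(=C=O)(=C=O)(=C=O)=C=O | starting material
9 | disodium pentacarbonylchromate, Na2Cr(CO)5 | [Na+].[Na+].O=C=[Cr-2](=C=O)(=C=O)(=C=O)=C=O | intermediate (not isolated)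
10 | sodium pentacarbonyl(acyl)chromate derived from 7 | [Na+].[O-]C(=[Cr](=C=O)(=C=O)(=C=O)(=C=O)=C=O)C1=C(C)CC[C@@]1(O[Si](CC)(CC)CC)C(C)C | intermediate (not isolated)
11 | pentacarbonyl{methoxy[(5R)-2-methyl-5-(propan-2-yl)-5-(triethylsilyloxy)cyclopent-1-en-1-yl]methylidene}chromium | COC(=[Cr](=C=O)(=C=O)(=C=O)(=C=O)=C=O)C1=C(C)CC[C@@]1(O[Si](CC)(CC)CC)C(C)C | intermediate
12 | pentacarbonyl{[(5R)-5-hydroxy-2-methyl-5-(propan-2-yl)cyclopent-1-en-1-yl](methoxy)methylidene}chromium | COC(=[Cr](=C=O)(=C=O)(=C=O)(=C=O)=C=O)C1=C(C)CC[C@@]1(O)C(C)C | intermediate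
13 | 3-methylbut-2-enal | CC(C)=CC=O | starting material
14 | (E)-tert-butyl(dimethyl)[(3-methylbuta-1,3-dien-1-yl)oxy]silane | C=C(C)/C=C/O[Si](C)(C)C(C)(C)C | intermediate
15 | (1R)-2-[(1S,2R)-2-{(E)-2-[(tert-butyldimethylsilyl)oxy]ethenyl}-1-methoxy-2-methylcyclopropyl]-3-methyl-1-(propan-2-yl)cyclopent-2-en-1-ol (cyclopentenyl and siloxyvinyl groups cis on the cyclopropane) | CO[C@]1(C[C@]1(C)/C=C/O[Si](C)(C)C(C)(C)C)C2=C(C)CC[C@@]2(O)C(C)C | intermediate (not isolated)
16 | (3R,8R,8aS)-8-{[tert-butyl(dimethyl)silyl]oxy}-4-methoxy-6,8a-dimethyl-3-(propan-2-yl)-1,2,3,5,8,8a-hexahydroazulen-3-ol | COC=2CC(C)=C[C@@H](O[Si](C)(C)C(C)(C)C)[C@@]3(C)CC[C@@](O)(C(C)C)C3=2 | intermediate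
17 | (3R,8R,8aS)-8-{[tert-butyl(dimethyl)silyl]oxy}-4-methoxy-6,8a-dimethyl-3-(propan-2-yl)-3-[(triethylsilyl)oxy]-1,2,3,5,8,8a-hexahydroazulene | COC=2CC(C)=C[C@@H](O[Si](C)(C)C(C)(C)C)[C@@]3(C)CC[C@@](O[Si](CC)(CC)CC)(C(C)C)C3=2 | intermediate
18 | (3R,3aR,8R,8aS)-8-{[tert-butyl(dimethyl)silyl]oxy}-6,8a-dimethyl-3-(propan-2-yl)-3-[(triethylsilyl)oxy]-2,3,3a,5,8,8a-hexahydroazulen-4(1H)-one | O=C2CC(C)=C[C@@H](O[Si](C)(C)C(C)(C)C)[C@@]3(C)CC[C@@](O[Si](CC)(CC)CC)(C(C)C)[C@H]23 | intermediate
19 | (3R,3aS,4R,8R,8aS)-8-{[tert-butyl(dimethyl)silyl]oxy}-6,8a-dimethyl-3-(propan-2-yl)-3-[(triethylsilyl)oxy]-1,2,3,3a,4,5,8,8a-octahydroazulen-4-ol | O[C@@H]2CC(C)=C[C@@H](O[Si](C)(C)C(C)(C)C)[C@@]3(C)CC[C@@](O[Si](CC)(CC)CC)(C(C)C)[C@H]23 | intermediate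
20 | (3R,3aS,4R,8R,8aS)-6,8a-dimethyl-3-(propan-2-yl)-1,2,3,3a,4,5,8,8a-octahydroazulene-3,4,8-triol | O[C@@H]2CC(C)=C[C@@H](O)[C@@]3(C)CC[C@@](O)(C(C)C)[C@H]23 | intermediate
21 | (3R,3aS,4R,8aS)-3,4-dihydroxy-6,8a-dimethyl-3-(propan-2-yl)-2,3,3a,4,5,8a-hexahydroazulen-8(1H)-one | O[C@@H]2CC(C)=CC(=O)[C@@]3(C)CC[C@@](O)(C(C)C)[C@H]23 | intermediate
22 | vanillic acid, 4-hydroxy-3-methoxybenzoic acid | COc1cc(C(=O)O)ccc1O | starting material
23 | tert-butyldimethylsilyl 4-{[tert-butyl(dimethyl)silyl]oxy}-3-methoxybenzoate | COc1cc(C(=O)O[Si](C)(C)C(C)(C)C)ccc1O[Si](C)(C)C(C)(C)C | intermediate (not isolated)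
24 | 4-{[tert-butyl(dimethyl)silyl]oxy}-3-methoxybenzoic acid | COc1cc(C(=O)O)ccc1O[Si](C)(C)C(C)(C)C | intermediate
25 | 4-{[tert-butyl(dimethyl)silyl]oxy}-3-methoxybenzoic 2,4,6-trichlorobenzoic anhydride | COc1cc(C(=O)OC(=O)c2c(Cl)cc(Cl)cc2Cl)ccc1O[Si](C)(C)C(C)(C)C | intermediate (not isolated)
26 | (3R,3aS,4R,8aS)-3-hydroxy-6,8a-dimethyl-8-oxo-3-(propan-2-yl)-1,2,3,3a,4,5,8,8a-octahydroazulen-4-yl 4-{[tert-butyl(dimethyl)silyl]oxy}-3-methoxybenzoate | COc1cc(C(=O)O[C@@H]2CC(C)=CC(=O)[C@@]3(C)CC[C@@](O)(C(C)C)[C@H]23)ccc1O[Si](C)(C)C(C)(C)C | intermediate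
27 | (3R,3aS,4R,8aS)-3-hydroxy-6,8a-dimethyl-8-oxo-3-(propan-2-yl)-1,2,3,3a,4,5,8,8a-octahydroazulen-4-yl 4-hydroxy-3-methoxybenzoate | COc1cc(C(=O)O[C@@H]2CC(C)=CC(=O)[C@@]3(C)CC[C@@](O)(C(C)C)[C@H]23)ccc1O | target

Total step count: 17. Longest linear sequence: 15 steps (1–7, 9–14, 16, 17); steps 8 and 15 are side branches.

Steps most likely to fail

Step 9. Three processes threaten it. The hindered carbene complex may lose CO and decompose before the diene is captured. The diene may be attacked through its enol ether bond, which leads to the regioisomeric ring. The Cope rearrangement may pass through the boat that lacks the hydrogen bond and so engage the wrong cyclopentene face. The fallback changes the carbene carrier and separates carbene transfer from rearrangement; it sets out from acid chloride 7 and comes back at 16. Mo(CO)6 and NaC10H8 give disodium pentacarbonylmolybdate F1, and acylation with 7 gives the sodium acylmolybdate F2. Methylation with MeOTf gives the silyl-protected molybdenum carbene complex F3, and HF·pyridine gives the hydroxy molybdenum carbene complex F4. Molybdenum alkoxycarbene complexes hand their carbene ligand to 1,3-dienes near room temperature, so F4 and 14 (THF, 25–40 °C, CO) should give cyclopropane 15 without thermal stress. Compound 15 is then isolated on base-treated silica and rearranged in a separate thermolysis (toluene, 115 °C) to 16, which lets the cyclopropanation and the Cope selectivity be examined one at a time.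

Step 11. Acid may ionise the C3 siloxy group through the enol ether, with vinylogous loss of the tertiary oxygen, instead of protonating C3a; the proton may also add from the face of the angular methyl and give the cis-fused ketone. The fallback avoids acid altogether; it sets out from 17 and comes back at 18. NBS with NaHCO3 in THF–H2O at 0 °C attacks the enol ether at C3a with electrophilic bromine, and collapse of the hemiketal with loss of methanol gives the 3a-bromo ketone F5 (bromohydroxylation of an enol ether). Bu3SnH with AIBN in benzene at 80 °C then replaces bromine by hydrogen through the C3a radical, which takes hydrogen from the stannane on its more open face, to give 18.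

Step 12. Hydride delivery may show poor or reversed facial selectivity and give the C4 epimer. The fallback turns that epimer into the ester with inversion; it sets out from 18 and comes back at 26. If reduction gives mainly the C4-epimeric alcohol F6, Mitsunobu esterification of F6 with acid 24 (PPh3, DIAD, toluene) should give the fully silylated ester F7 with the required C4 configuration. HF·pyridine in THF then removes the two alkyl silyl ethers and leaves the aryl silyl ether, giving the C8 allylic alcohol F8. MnO2 oxidises F8 to 26, and step 17 follows.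

Further compounds
F1 | step 9 | disodium pentacarbonylmolybdate, Na2Mo(CO)5 | [Na+].[Na+].O=C=[Mo-2](=C=O)(=C=O)(=C=O)=C=O
F2 | step 9 | sodium pentacarbonyl(acyl)molybdate derived from 7 | [Na+].[O-]C(=[Mo](=C=O)(=C=O)(=C=O)(=C=O)=C=O)C1=C(C)CC[C@@]1(O[Si](CC)(CC)CC)C(C)C
F3 | step 9 | pentacarbonyl{methoxy[(5R)-2-methyl-5-(propan-2-yl)-5-(triethylsilyloxy)cyclopent-1-en-1-yl]methylidene}molybdenum | COC(=[Mo](=C=O)(=C=O)(=C=O)(=C=O)=C=O)C1=C(C)CC[C@@]1(O[Si](CC)(CC)CC)C(C)C
F4 | step 9 | pentacarbonyl{[(5R)-5-hydroxy-2-methyl-5-(propan-2-yl)cyclopent-1-en-1-yl](methoxy)methylidene}molybdenum | COC(=[Mo](=C=O)(=C=O)(=C=O)(=C=O)=C=O)C1=C(C)CC[C@@]1(O)C(C)C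
F5 | step 11 | 3a-bromo derivative of ketone 18 (C3a configuration immaterial) | O=C1CC(C)=C[C@@H](O[Si](C)(C)C(C)(C)C)[C@@]2(C)CC[C@@](O[Si](CC)(CC)CC)(C(C)C)C12Br
F6 | step 12 | (3R,3aS,4S,8R,8aS)-8-{[tert-butyl(dimethyl)silyl]oxy}-6,8a-dimethyl-3-(propan-2-yl)-3-[(triethylsilyl)oxy]-1,2,3,3a,4,5,8,8a-octahydroazulen-4-ol (C4 epimer of 19) | O[C@H]2CC(C)=C[C@@H](O[Si](C)(C)C(C)(C)C)[C@@]3(C)CC[C@@](O[Si](CC)(CC)CC)(C(C)C)[C@H]23
F7 | step 12 | (3R,3aS,4R,8R,8aS)-8-{[tert-butyl(dimethyl)silyl]oxy}-6,8a-dimethyl-3-(propan-2-yl)-3-[(triethylsilyl)oxy]-1,2,3,3a,4,5,8,8a-octahydroazulen-4-yl 4-{[tert-butyl(dimethyl)silyl]oxy}-3-methoxybenzoate | COc1cc(C(=O)O[C@@H]2CC(C)=C[C@@H](O[Si](C)(C)C(C)(C)C)[C@@]3(C)CC[C@@](O[Si](CC)(CC)CC)(C(C)C)[C@H]23)ccc1O[Si](C)(C)C(C)(C)C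
F8 | step 12 | (3R,3aS,4R,8R,8aS)-3,8-dihydroxy-6,8a-dimethyl-3-(propan-2-yl)-1,2,3,3a,4,5,8,8a-octahydroazulen-4-yl 4-{[tert-butyl(dimethyl)silyl]oxy}-3-methoxybenzoate | COc1cc(C(=O)O[C@@H]2CC(C)=C[C@@H](O)[C@@]3(C)CC[C@@](O)(C(C)C)[C@H]23)ccc1O[Si](C)(C)C(C)(C)C
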